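(Readings and results are calculated with constants of no real substance; the scatter is artificial.)

Left-handed substrate and left-handed product together hold a constant amount through the earlier runs: their last readings add to 49.7% in ash and 49.5% in oak, against 50.0% charged. Within the scatter the product climbs to the last reading, so I put its maximum in this flask at the end of the time allowed.

| setting | elm | ash | oak | flask |
|---|---|---|---|---|
| left-handed substrate | 0.050 M | 0.050 M | 0.050 M | 0.050 M |
| right-handed substrate | 0.050 M | 0.050 M | 0.050 M | 0.050 M |
| reagent | 0.020 M | 0.080 M | 0.040 M | 0.0400 M |
| catalyst | 0.24 mM | 0.24 mM | 0.48 mM | 0.24 mM |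
| remark | run made earlier | run made earlier | run made earlier |  |
| time |  |  |  | 1.5 h |

| run | time / min | left-handed product / % | left-handed substrate / % |
|---|---|---|---|
| elm | 25.0 | 5.4 | 43.2 |
| elm | 30.0 | 6.9 | 42.0 |
| elm | 40.0 | 9.1 | 40.9 |
| elm | 60.0 | 10.0 | 39.9 |
| elm | 80.0 | 12.0 | 38.3 |
| elm | 120 | 12.4 | 35.9 |
| ash | 25.0 | 22.9 | 28.5 |
| ash | 30.0 | 22.5 | 25.5 |
| ash | 40.0 | 27.0 | 22.0 |
| ash | 60.0 | 31.5 | 17.8 |
| ash | 80.0 | 36.2 | 12.6 |
| ash | 120 | 40.0 | 9.7 |
| oak | 25.0 | 18.3 | 31.8 |
| oak | 30.0 | 19.3 | 29.6 |
| oak | 50.0 | 23.3 | 27.0 |
| oak | 80.0 | 26.4 | 22.6 |
| oak | 120 | 28.7 | 20.8 |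

(readings scatter by 1 percentage point)

- catalyst is single-handed; left-handed substrate and right-handed substrate are mirror images of each other, charged as a racemate, each of them at the stated concentration

- the moment within 1.5 h at which there is most left-handed product
- the amount of left-handed product, in percent of the left-handed substrate and right-handed substrate together charged, at that time
- the first time at which left-handed product reaches 16%, in the same percent

The bench rule is that, with equal charges, product follows catalyst multiplied by time. This flask differs from oak in having half the catalyst, so its 1.5 h counts as 45.0 min of oak, where I interpolate 22.3%. Scaling oak's first reading down through the origin puts 16% in this flask at 0.729 h, a late limit, since the curve bends.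

Reagent is the limiting reagent here, so I divide by its charge, 40.0% of both substrates, and call the result the reagent yield, 0.558: left-handed product per reagent charged at this catalyst-time. The yield has a border: at the same catalyst-time, elm, with reagent to left-handed substrate at 0.400, reads 0.605, while ash, at 1.60, reads 0.464. The yield therefore shifts with the reagent charge, with substrate charge and catalyst-time held, so I carry it from oak to this flask, which have the same charges of reagent, 0.0400 M, and of left-handed substrate, 0.050 M, a ratio of 0.800.

The forecast gives 22.5% at 1.5 h, and 16% at 0.67 h, earlier than my limit, on the same route: “Flask at 90 min therefore equals oak at 45 min”.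

The flask gives 22.9% at 1.50 h, and 16% at 0.687 h.

    reagent + catalyst + left-handed substrate → catalyst + left-handed product (k = 1400 M⁻² min⁻¹)
    reagent + catalyst + right-handed substrate → catalyst + right-handed product (k = 360 M⁻² min⁻¹)

Reagent goes to left-handed product 3.2 times as fast as to right-handed product at 0.406 h, and 2.5 times at 1.50 h. The flask ends with 7.29% right-handed product beside 22.9% left-handed product, a yield of 0.573 against my 0.558. The neighbouring flask with 0.024 M reagent has a ratio of 0.480, below this flask's, so the yield of 0.558 gives 13.4%, which I expect to fall short; the computed value is 14.8%.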